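(The numbers in the tables stem from a simulated flask for substances that don't exist, noise included.)

The east run, with 20 mM of free catalyst, made product at 5.78 mM s⁻¹ over its 4.00 min, and the north run, with 30 mM, at 8.43 mM s⁻¹ over its 120 s.

all flasks: gas 200 mM (held)
- north: starting material 3 M; free catalyst 30 mM; the very flask that is asked about, followed so far
- east: starting material 3 M; free catalyst 20 mM; run made earlier
- flask: starting material 3.0 M; free catalyst 30 mM

north run (percent of the starting material charged)

| time / s | product / % | starting material / % |
|---|---|---|
| 10.0 | 2.0 | 96.4 |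
| 20.0 | 4.8 | 94.8 |
| 30.0 | 7.9 | 91.9 |
| 50.0 | 14.6 | 85.1 |
| 80.0 | 22.8 | 77.0 |
| 90.0 | 24.8 | 74.3 |
| 120 | 33.7 | 66.9 |

east run (percent of the starting material charged)

| time / min | product / % | starting material / % |
|---|---|---|
| 0.333 | 3.6 | 96.3 |
| 0.500 | 5.8 | 94.9 |
| 0.667 | 7.2 | 92.2 |
| 1.00 | 12.7 | 88.7 |
| 1.50 | 19.7 | 79.6 |
| 2.50 | 30.2 | 70.2 |
| 4.00 | 46.2 | 55.9 |

(scatter of a reading: 1 percentage point)

* factor on the rate of making product when 50% of the starting material are converted if free catalyst is charged twice over
* factor on the rate when 50% of the starting material are converted if free catalyst is charged at 300 mM instead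

- at the start none of reagent is dissolved
- steps that have been proposed: catalyst intermediate C -> free catalyst + product; starting material + free catalyst <-> catalyst intermediate A; reagent + catalyst intermediate A -> catalyst intermediate B; gas <-> reagent; free catalyst + released group -> spent catalyst; catalyst intermediate B <-> released group + catalyst intermediate C

As readings, the turnover per catalyst (turnover frequency) was 0.289 s⁻¹ in the east run and 0.281 s⁻¹ in the north run, close to equal. So I took plain proportion as the zero of my scale: the factor on the rate equals the factor on the catalyst.

The proposed round uses one reagent per turn, which left two rates to compare. One was what the gas had been seen to deliver in the north run, 8.43 mM s⁻¹. The other was what 300 mM would ask: 84.2 mM s⁻¹, the reagent demand, meaning catalyst charged times turnover per catalyst. That demand stood 10.0 times above what had been seen. The doubled charge would ask 16.9 mM s⁻¹. I expected about 2 for the doubled charge and less than 10.0 at 300 mM, but I could set no figure.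

The forecast gave 1.95 and 7, in its words “So I expect less than tenfold”.

The flask gave 2.23 and 4.80, and the factor at 300 mM came out below the forecast's.

    catalyst intermediate C → free catalyst + product (k = 210 s⁻¹)
    starting material + free catalyst ⇌ catalyst intermediate A (K = 0.880 L mol⁻¹, k = 1.50 L mol⁻¹ s⁻¹)
    reagent + catalyst intermediate A → catalyst intermediate B (k = 4.20 L mol⁻¹ s⁻¹)
    gas ⇌ reagent, rate k4*(csat - [reagent]) (kL = 0.130 s⁻¹)
    free catalyst + released group → spent catalyst (k = 0.0110 L mol⁻¹ s⁻¹)
    catalyst intermediate B ⇌ released group + catalyst intermediate C (K = 1.30 M, k = 3.70 s⁻¹)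

With these constants the gas delivers 26.0 mM s⁻¹ of reagent when none is dissolved, and the demand of 84.2 mM s⁻¹ at 300 mM stands 3.24 times above that, while the doubled charge's 16.9 mM s⁻¹ stays below it. In the 30 mM flask at 2.00 min, reagent stood at 0.142 M against the 200 mM of gas held, so the gas was delivering 7.51 mM s⁻¹.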